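**Retrosynthetic overview**

1. Feature: in the lactone ring, C8' (the carbon carrying the ring-B benzyl carbon C7') is a lone CH whose ring neighbours are the O-CH2 carbon C9' and, before ring A is attached, the CH2 carbon C8. It is therefore the α-carbon of a glutamate-derived γ-butyrolactone whose carbonyl sits provisionally at C9' and is later transposed to C9.
2. Target ⇐ acetonide hydrolysis and hydrogenolysis ⇐ trans benzylation at C8 of the (R)-β-(ring-B-benzyl) butyrolactone with the ring-A benzyl bromide.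
3. That lactone ⇐ lactol oxidation ⇐ periodate cleavage of the (2R,4S)-2-(ring-B-arylmethyl)pentane-1,4,5-triol with closure of the C9–O bond ⇐ hydride reduction and desilylation ⇐ trans alkylation of the L-glutamate-derived (S)-silyloxymethyl lactone with the ring-B benzyl bromide.
4. Ring-B bromide ⇐ Appel bromination, acetonide formation, LiAlH4 ⇐ Evans syn-aldol of an (S)-benzyloxazolidinone aryloxyacetyl imide (from methyl vanillate) with O-benzylvanillin; this sets C7''/C8'' threo with the C8''–O–C4' ether already in place.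
5. Ring order: 1,3-dioxane (protective) → glutamate lactone alkylated and opened → tetrahydrofuranol (key step) → butyrolactone of the target.

Key step: step 13

Remark: lignan labels are used (ring A with C7–C9 on the lactone α-carbon, C9 = C=O; ring B with C7'–C9' on the β-carbon, C9' = OCH2; ring C with C7''–C9'' in the glycerol unit). The SMILES is read as (8R,8'R,7''R,8''R), a trans lactone with a threo side chain. "ArB" stands for 4-{[(4R,5R)-4-(4-benzyloxy-3-methoxyphenyl)-2,2-dimethyl-1,3-dioxan-5-yl]oxy}-3-methoxyphenyl. The oxazolidinone, bromoacetyl bromide, methyl vanillate, O-benzylvanillin and 4-benzyloxy-3-methoxybenzyl alcohol are taken as commercial.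

**Route**

Step 1
Reactants: 1 L-glutamic acid
Product: 2 (S)-5-oxotetrahydrofuran-2-carboxylic acid
Conditions: NaNO2, aq. HCl, 0 °C → rt
Reagents that add atoms: none
Why: Diazotisation of the α-amino acid is followed by displacement of N2 by the α-carboxylate (α-lactone) and reopening by the γ-carboxyl group, so two inversions give net retention and the (S)-lactone acid (deaminative lactonisation).

Step 2
Reactants: 2 (S)-5-oxotetrahydrofuran-2-carboxylic acid
Product: 3 (S)-5-(hydroxymethyl)dihydrofuran-2(3H)-one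
Conditions: BH3·SMe2, THF, 0 °C → rt; MeOH quench
Reagents that add atoms: none
Why: Borane reduces the free carboxylic acid through an acyloxyborane much faster than the lactone (chemoselective borane reduction) and does not touch the stereocentre.

Step 3
Reactants: 3 (S)-5-(hydroxymethyl)dihydrofuran-2(3H)-one
Product: 4 (S)-5-{[(tert-butyldiphenylsilyl)oxy]methyl}dihydrofuran-2(3H)-one
Conditions: t-BuPh2SiCl, imidazole, DMF, 0 °C → rt
Reagents that add atoms: tert-butyl(chloro)diphenylsilane, CC(C)(C)[Si](Cl)(c1ccccc1)c1ccccc1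
Why: Standard silylation of the primary alcohol installs a bulky, base-stable and fluoride-labile group that later shields one face of the lactone enolate.

Step 4
Reactants: 5 (S)-4-benzyloxazolidin-2-one; 6 bromoacetyl bromide
Product: 8 (S)-4-benzyl-3-(bromoacetyl)oxazolidin-2-one, via N-lithio oxazolidinone 7 (not isolated)
Conditions: n-BuLi, THF, −78 °C; then 6, −78 → 0 °C
Reagents that add atoms: none
Why: N-Acylation of the lithiated auxiliary takes place at the acyl bromide, which is far more electrophilic than the alkyl bromide at −78 °C.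

Step 5
Reactants: 8 (S)-4-benzyl-3-(bromoacetyl)oxazolidin-2-one; 9 methyl vanillate (methyl 4-hydroxy-3-methoxybenzoate)
Product: 10 methyl 4-{2-[(S)-4-benzyl-2-oxooxazolidin-3-yl]-2-oxoethoxy}-3-methoxybenzoate
Conditions: K2CO3, acetone, rt
Reagents that add atoms: none
Why: Williamson etherification, in which the soft phenoxide displaces the activated α-bromide by SN2 faster than it attacks the imide carbonyl, builds the future C8''–O–C4' ether before any stereocentre exists.

Step 6
Reactants: 10 methyl 4-{2-[(S)-4-benzyl-2-oxooxazolidin-3-yl]-2-oxoethoxy}-3-methoxybenzoate; 11 4-(benzyloxy)-3-methoxybenzaldehyde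
Product: 13 methyl 4-({(1R,2S)-1-[4-(benzyloxy)-3-methoxyphenyl]-3-[(S)-4-benzyl-2-oxooxazolidin-3-yl]-1-hydroxy-3-oxopropan-2-yl}oxy)-3-methoxybenzoate, via dibutylboron Z-enolate 12 (not isolated)
Conditions: Bu2BOTf, iPr2NEt, CH2Cl2, −78 → 0 °C; then 11, −78 → 0 °C; pH 7 buffer, MeOH, H2O2
Reagents that add atoms: none
Why: Evans syn-aldol, in which the Z-boron enolate reacts through a Zimmerman–Traxler chair and the benzyl group of the (S)-auxiliary blocks one enolate face, should set C7'' (R) and C8'' (S here, R once C9'' is reduced) as the syn (threo) pair.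

Step 7
Reactants: 13 syn-aldol imide
Product: 14 (1R,2R)-1-[4-(benzyloxy)-3-methoxyphenyl]-2-[4-(hydroxymethyl)-2-methoxyphenoxy]propane-1,3-diol
Conditions: LiAlH4, THF, 0 °C
Reagents that add atoms: none
Why: Hydride reduction cleaves the imide to the primary alcohol C9'' with release of the auxiliary and reduces the aryl methyl ester to the ring-B benzylic alcohol, without touching either stereocentre.

Step 8
Reactants: 14 triol
Product: 15 ArB-methanol, i.e. [4-({(4R,5R)-4-[4-(benzyloxy)-3-methoxyphenyl]-2,2-dimethyl-1,3-dioxan-5-yl}oxy)-3-methoxyphenyl]methanol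
Conditions: Me2C(OMe)2, pyridinium p-toluenesulfonate (cat.), acetone, rt; aq. NaHCO3
Reagents that add atoms: 2,2-dimethoxypropane, COC(C)(C)OC
Why: Acid-catalysed transketalisation should close the 7'',9''-diol to the 1,3-dioxane with aryl and aryloxy groups cis, while the lone benzylic hydroxyl can form only an acyclic mixed ketal that is lost on aqueous work-up.

Step 9
Reactants: 15 ArB-methanol
Product: 16 ArB-methyl bromide, i.e. (4R,5R)-4-[4-(benzyloxy)-3-methoxyphenyl]-5-[4-(bromomethyl)-2-methoxyphenoxy]-2,2-dimethyl-1,3-dioxane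
Conditions: CBr4, PPh3, CH2Cl2, 0 °C; used at once
Reagents that add atoms: carbon tetrabromide, BrC(Br)(Br)Br
Why: Appel bromination goes through an alkoxyphosphonium salt under neutral conditions, so the benzylic alcohol is exchanged for bromide without HBr that would open the acetonide.

Step 10
Reactants: 4 (S)-5-{[(tert-butyldiphenylsilyl)oxy]methyl}dihydrofuran-2(3H)-one; 16 ArB-methyl bromide
Product: 18 (3R,5S)-3-(ArB-methyl)-5-{[(tert-butyldiphenylsilyl)oxy]methyl}dihydrofuran-2(3H)-one, via lithium enolate 17 (not isolated)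
Conditions: LiN(iPr)2, THF, −78 °C; then 16, THF/DMPU, −78 → −40 °C; chromatography
Reagents that add atoms: none
Why: Lactone enolate alkylation, in which the benzylic bromide approaches anti to the C5 silyloxymethyl group, should give the 3,5-trans product and so set the future C8' as R; the minor cis isomer must be removed here because it would become the C8' epimer after step 13.

Step 11
Reactants: 18 trans-alkylated lactone
Product: 19 (2R,4S)-2-(ArB-methyl)-5-[(tert-butyldiphenylsilyl)oxy]pentane-1,4-diol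
Conditions: LiAlH4, THF, 0 °C
Reagents that add atoms: none
Why: Hydride reduction opens the lactone to the 1,4-diol, turning the carbonyl carbon into the future C9' hydroxymethyl group; silyl ether, acetonide and benzyl ether are inert.

Step 12
Reactants: 19 silyl ether diol
Product: 20 (2R,4S)-2-(ArB-methyl)pentane-1,4,5-triol
Conditions: Bu4NF, THF, rt
Reagents that add atoms: none
Why: Fluoride-mediated desilylation exposes the terminal 1,2-diol under conditions that leave the acetonide and all ethers untouched.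

Step 13
Reactants: 20 (2R,4S)-2-(ArB-methyl)pentane-1,4,5-triol
Product: 22 (4R)-4-(ArB-methyl)tetrahydrofuran-2-ol (anomer mixture), via hydroxy aldehyde 21 (not isolated)
Conditions: NaIO4, NaHCO3, THF/H2O, 0 °C → rt
Reagents that add atoms: none
Why: Periodate condenses with the C4/C5 vicinal diol of 20 to a cyclic periodate ester that fragments (Malaprade glycol cleavage), releasing C5 (the former glutamate carboxyl carbon) as formaldehyde and turning C4 (the former glutamate α-carbon, the future C9) into the aldehyde of 21, so the stereocentre that steered step 10 is erased. The C1 hydroxyl (the future O–C9') then adds to this aldehyde in a 5-exo-trig closure, forming the C9–O bond and the tetrahydrofuran-2-ol ring of 22; the closest known reaction type is glycol cleavage with spontaneous γ-lactol formation, used to transpose the carbonyl of chiral-pool γ-butyrolactones. The only new stereocentre is the anomeric carbon, which is left uncontrolled because step 14 makes it trigonal. C8' is not touched and keeps the R configuration set in step 10, but the trans purity of 18 becomes the diastereomeric purity of 22 at C8'. The step needs chemoselectivity for one diol: 20 has a single free vicinal diol, the side-chain oxygens are 1,3-related and locked in the acetonide, and the NaHCO3 buffer keeps the medium from hydrolysing that acetonide.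

Step 14
Reactants: 22 lactol
Product: 23 (R)-4-(ArB-methyl)dihydrofuran-2(3H)-one
Conditions: TEMPO (cat.), PhI(OAc)2, CH2Cl2, rt
Reagents that add atoms: none
Why: Oxoammonium-mediated oxidation of the hemiacetal, the only free hydroxyl, gives the lactone with the carbonyl now at C9, under conditions mild enough for the acetonide and the electron-rich arenes.

Step 15
Reactants: 24 [4-(benzyloxy)-3-methoxyphenyl]methanol
Product: 25 1-(benzyloxy)-4-(bromomethyl)-2-methoxybenzene
Conditions: PBr3, Et2O, 0 °C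
Reagents that add atoms: phosphorus tribromide, BrP(Br)Br
Why: Bromination of a primary benzylic alcohol through its phosphite ester is a standard SN2 exchange.

Step 16
Reactants: 23 (R)-4-(ArB-methyl)dihydrofuran-2(3H)-one; 25 1-(benzyloxy)-4-(bromomethyl)-2-methoxybenzene
Product: 27 (3R,4R)-3-[4-(benzyloxy)-3-methoxybenzyl]-4-(ArB-methyl)dihydrofuran-2(3H)-one, via lithium enolate 26 (not isolated)
Conditions: LiN(SiMe3)2, THF, −78 °C; then 25, DMPU, −78 → −30 °C
Reagents that add atoms: none
Why: Enolate alkylation of a β-substituted butyrolactone, in which the electrophile enters anti to the C8' benzyl group, should form the C8–C7 bond with the trans (8R,8'R) relationship.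

Step 17
Reactants: 27 fully protected lactone
Product: 28 (3R,4R)-3-[4-(benzyloxy)-3-methoxybenzyl]-4-[4-({(1R,2R)-1-[4-(benzyloxy)-3-methoxyphenyl]-1,3-dihydroxypropan-2-yl}oxy)-3-methoxybenzyl]dihydrofuran-2(3H)-one
Conditions: AcOH/H2O/THF, 40 °C
Reagents that add atoms: none
Why: Mild aqueous acid hydrolyses the 1,3-dioxane ketal through the acetone-derived oxocarbenium ion, not by ionising the benzylic C7''–O bond, so the 7'',9''-diol is freed while lactone and ethers persist.

Step 18
Reactants: 28 bis(benzyl ether) diol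
Product: 29 CNP0144301.3, (3R,4R)-4-[4-({(1R,2R)-1,3-dihydroxy-1-(4-hydroxy-3-methoxyphenyl)propan-2-yl}oxy)-3-methoxybenzyl]-3-(4-hydroxy-3-methoxybenzyl)dihydrofuran-2(3H)-one
Conditions: H2 (1 atm), Pd/C, EtOAc/EtOH, rt
Reagents that add atoms: none
Why: Catalytic hydrogenolysis cleaves the two aryl benzyl ethers under neutral conditions, under which the secondary benzylic C7'' hydroxyl, the lactone and the alkyl aryl ether are expected to survive.

**Compound list**

1 | L-glutamic acid | N[C@@H](CCC(=O)O)C(=O)O | starting material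
2 | (S)-5-oxotetrahydrofuran-2-carboxylic acid | O=C1CC[C@@H](C(=O)O)O1 | intermediate
3 | (S)-5-(hydroxymethyl)dihydrofuran-2(3H)-one | O=C1CC[C@@H](CO)O1 | intermediate
4 | (S)-5-{[(tert-butyldiphenylsilyl)oxy]methyl}dihydrofuran-2(3H)-one | O=C1CC[C@@H](CO[Si](c2ccccc2)(c2ccccc2)C(C)(C)C)O1 | intermediate
5 | (S)-4-benzyloxazolidin-2-one | O=C1N[C@@H](Cc2ccccc2)CO1 | starting material
6 | bromoacetyl bromide | BrCC(Br)=O | starting material
7 | N-lithio (S)-4-benzyloxazolidin-2-one (not isolated) | [Li]N1C(=O)OC[C@@H]1Cc1ccccc1 | intermediate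
8 | (S)-4-benzyl-3-(bromoacetyl)oxazolidin-2-one | O=C(CBr)N1C(=O)OC[C@@H]1Cc1ccccc1 | intermediate
9 | methyl vanillate | COC(=O)c1ccc(O)c(OC)c1 | starting material
10 | methyl 4-{2-[(S)-4-benzyl-2-oxooxazolidin-3-yl]-2-oxoethoxy}-3-methoxybenzoate | COC(=O)c1ccc(OCC(=O)N2C(=O)OC[C@@H]2Cc2ccccc2)c(OC)c1 | intermediate
11 | 4-(benzyloxy)-3-methoxybenzaldehyde | COc1cc(C=O)ccc1OCc1ccccc1 | starting material
12 | dibutylboron Z-enolate of 10 (not isolated) | CCCCB(CCCC)O/C(=C\Oc1ccc(C(=O)OC)cc1OC)N1C(=O)OC[C@@H]1Cc1ccccc1 | intermediate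
13 | syn-aldol imide, (2S,3R) in the acyl chain | COC(=O)c1ccc(O[C@H](C(=O)N2C(=O)OC[C@@H]2Cc2ccccc2)[C@H](O)c2ccc(OCc3ccccc3)c(OC)c2)c(OC)c1 | intermediate
14 | (1R,2R)-1-[4-(benzyloxy)-3-methoxyphenyl]-2-[4-(hydroxymethyl)-2-methoxyphenoxy]propane-1,3-diol | OCc1ccc(O[C@H](CO)[C@H](O)c2ccc(OCc3ccccc3)c(OC)c2)c(OC)c1 | intermediate
15 | ArB-methanol, (4R,5R)-acetonide | OCc1ccc(O[C@@H]2COC(C)(C)O[C@@H]2c3ccc(OCc4ccccc4)c(OC)c3)c(OC)c1 | intermediate
16 | ArB-methyl bromide, (4R,5R)-acetonide | BrCc1ccc(O[C@@H]2COC(C)(C)O[C@@H]2c3ccc(OCc4ccccc4)c(OC)c3)c(OC)c1 | intermediate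
17 | lithium enolate of 4 (not isolated) | [Li]OC1=CC[C@@H](CO[Si](c2ccccc2)(c2ccccc2)C(C)(C)C)O1 | intermediate
18 | (3R,5S)-3-(ArB-methyl)-5-{[(tert-butyldiphenylsilyl)oxy]methyl}dihydrofuran-2(3H)-one (3,5-trans) | O=C1[C@H](Cc2ccc(O[C@@H]3COC(C)(C)O[C@@H]3c4ccc(OCc5ccccc5)c(OC)c4)c(OC)c2)C[C@@H](CO[Si](c6ccccc6)(c7ccccc7)C(C)(C)C)O1 | intermediate
19 | (2R,4S)-2-(ArB-methyl)-5-[(tert-butyldiphenylsilyl)oxy]pentane-1,4-diol | OC[C@H](Cc1ccc(O[C@@H]2COC(C)(C)O[C@@H]2c3ccc(OCc4ccccc4)c(OC)c3)c(OC)c1)C[C@H](O)CO[Si](c5ccccc5)(c6ccccc6)C(C)(C)C | intermediate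
20 | (2R,4S)-2-(ArB-methyl)pentane-1,4,5-triol | OC[C@H](Cc1ccc(O[C@@H]2COC(C)(C)O[C@@H]2c3ccc(OCc4ccccc4)c(OC)c3)c(OC)c1)C[C@H](O)CO | intermediate
21 | (R)-3-(ArB-methyl)-4-hydroxybutanal (not isolated) | O=CC[C@H](CO)Cc1ccc(O[C@@H]2COC(C)(C)O[C@@H]2c3ccc(OCc4ccccc4)c(OC)c3)c(OC)c1 | intermediate
22 | (4R)-4-(ArB-methyl)tetrahydrofuran-2-ol, anomer mixture | OC1C[C@@H](Cc2ccc(O[C@@H]3COC(C)(C)O[C@@H]3c4ccc(OCc5ccccc5)c(OC)c4)c(OC)c2)CO1 | intermediate
23 | (R)-4-(ArB-methyl)dihydrofuran-2(3H)-one | O=C1C[C@@H](Cc2ccc(O[C@@H]3COC(C)(C)O[C@@H]3c4ccc(OCc5ccccc5)c(OC)c4)c(OC)c2)CO1 | intermediate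
24 | [4-(benzyloxy)-3-methoxyphenyl]methanol | COc1cc(CO)ccc1OCc1ccccc1 | starting material
25 | 1-(benzyloxy)-4-(bromomethyl)-2-methoxybenzene | COc1cc(CBr)ccc1OCc1ccccc1 | intermediate
26 | lithium enolate of 23 (not isolated) | [Li]OC1=C[C@@H](Cc2ccc(O[C@@H]3COC(C)(C)O[C@@H]3c4ccc(OCc5ccccc5)c(OC)c4)c(OC)c2)CO1 | intermediate
27 | (3R,4R)-3-[4-(benzyloxy)-3-methoxybenzyl]-4-(ArB-methyl)dihydrofuran-2(3H)-one | COc1cc(C[C@H]2C(=O)OC[C@@H]2Cc2ccc(O[C@@H]3COC(C)(C)O[C@@H]3c4ccc(OCc5ccccc5)c(OC)c4)c(OC)c2)ccc1OCc1ccccc1 | intermediate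
28 | 7'',9''-diol bis(benzyl ether), (8R,8'R,7''R,8''R) | COc1cc(C[C@H]2C(=O)OC[C@@H]2Cc2ccc(O[C@H](CO)[C@H](O)c3ccc(OCc4ccccc4)c(OC)c3)c(OC)c2)ccc1OCc1ccccc1 | intermediate
29 | CNP0144301.3 | COc1cc(C[C@H]2C(=O)OC[C@@H]2Cc2ccc(O[C@H](CO)[C@H](O)c3ccc(O)c(OC)c3)c(OC)c2)ccc1O | target

**Totals**

Total step count: 18. Longest linear sequence: 14 steps (steps 4 to 14, then 16 to 18).

**Steps most likely to fail**

Step 10. Facial discrimination in the enolate alkylation may be incomplete, and the electron-rich benzylic bromide 16 may ionise or decompose before it is captured. The fallback sets out from 15 and 4 and comes back at 18. Alcohol 15 is oxidised with MnO2 in CH2Cl2 to the ring-B benzaldehyde F1. Addition of lithium enolate 17 (from 4, LiN(iPr)2, THF, −78 °C) should give the β-hydroxy lactone F2, with the new C–C bond again formed anti to the silyloxymethyl group; the carbinol epimers are of no consequence. Treatment with 1,1'-thiocarbonyldiimidazole and DMAP gives the O-(imidazol-1-ylthiocarbonyl) derivative F3, and Barton–McCombie reduction (Bu3SnH, AIBN, toluene, 90 °C) removes the benzylic oxygen to reach 18.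

Step 6. The aldol addition may stall with the poorly electrophilic, electron-rich aldehyde, or the adduct may revert by retro-aldol on work-up, eroding the syn selectivity. The fallback sets out from 9 and 11 and comes back at 14. Phenol 9 is alkylated with methyl bromoacetate (K2CO3, acetone) to the aryloxyacetate diester F4. Its lithium enolate (LiN(iPr)2, THF, −78 °C) adds to 11 to give the racemic hydroxy ester F5 as a diastereomer mixture, which Dess–Martin periodinane oxidises to the configurationally labile β-keto ester F6. Asymmetric transfer hydrogenation with dynamic kinetic resolution (RuCl(p-cymene)[(S,S)-N-tosyl-1,2-diphenylethylenediamine], HCO2H/Et3N) is a reaction type known to give syn α-alkoxy β-hydroxy esters and should deliver the (2S,3R)-syn hydroxy ester F7. The catalyst enantiomer is chosen to give the (3R) carbinol; by analogy with aryl ketone reductions this is expected to be the (S,S) complex. LiAlH4 then reduces both esters of F7 to triol 14.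

Step 5. The phenoxide may attack the imide carbonyl of 8 (acyl transfer with loss of the auxiliary) in competition with displacement of bromide. The fallback sets out from 9 and 5 and comes back at 10. Phenol 9 is alkylated with tert-butyl bromoacetate (K2CO3, DMF) to the tert-butyl aryloxyacetate F8. The tert-butyl ester is cleaved with CF3CO2H in CH2Cl2 to the aryloxyacetic acid F9. This is activated as the mixed pivalic anhydride F10 (t-BuCOCl, Et3N, THF, −20 °C), which acylates 5 in the presence of LiCl to give 10.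

**Further compounds**

F1 | step 10 | 4-({(4R,5R)-4-[4-(benzyloxy)-3-methoxyphenyl]-2,2-dimethyl-1,3-dioxan-5-yl}oxy)-3-methoxybenzaldehyde | O=Cc1ccc(O[C@@H]2COC(C)(C)O[C@@H]2c3ccc(OCc4ccccc4)c(OC)c3)c(OC)c1
F2 | step 10 | (3S,5S)-3-[ArB(hydroxy)methyl]-5-{[(tert-butyldiphenylsilyl)oxy]methyl}dihydrofuran-2(3H)-one, 3,5-trans, carbinol epimers | O=C1[C@H](C(O)c2ccc(O[C@@H]3COC(C)(C)O[C@@H]3c4ccc(OCc5ccccc5)c(OC)c4)c(OC)c2)C[C@@H](CO[Si](c6ccccc6)(c7ccccc7)C(C)(C)C)O1
F3 | step 10 | O-(imidazol-1-ylthiocarbonyl) derivative of F2 | O=C1[C@H](C(OC(=S)n2ccnc2)c3ccc(O[C@@H]4COC(C)(C)O[C@@H]4c5ccc(OCc6ccccc6)c(OC)c5)c(OC)c3)C[C@@H](CO[Si](c7ccccc7)(c8ccccc8)C(C)(C)C)O1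
F4 | step 6 | methyl 3-methoxy-4-(2-methoxy-2-oxoethoxy)benzoate | COC(=O)COc1ccc(C(=O)OC)cc1OC
F5 | step 6 | methyl 3-[4-(benzyloxy)-3-methoxyphenyl]-3-hydroxy-2-[2-methoxy-4-(methoxycarbonyl)phenoxy]propanoate, racemic diastereomer mixture | COC(=O)c1ccc(OC(C(=O)OC)C(O)c2ccc(OCc3ccccc3)c(OC)c2)c(OC)c1
F6 | step 6 | methyl 3-[4-(benzyloxy)-3-methoxyphenyl]-2-[2-methoxy-4-(methoxycarbonyl)phenoxy]-3-oxopropanoate | COC(=O)c1ccc(OC(C(=O)OC)C(=O)c2ccc(OCc3ccccc3)c(OC)c2)c(OC)c1
F7 | step 6 | methyl (2S,3R)-3-[4-(benzyloxy)-3-methoxyphenyl]-3-hydroxy-2-[2-methoxy-4-(methoxycarbonyl)phenoxy]propanoate | COC(=O)c1ccc(O[C@H](C(=O)OC)[C@H](O)c2ccc(OCc3ccccc3)c(OC)c2)c(OC)c1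
F8 | step 5 | methyl 4-(2-tert-butoxy-2-oxoethoxy)-3-methoxybenzoate | CC(C)(C)OC(=O)COc1ccc(C(=O)OC)cc1OC
F9 | step 5 | 2-[2-methoxy-4-(methoxycarbonyl)phenoxy]acetic acid | OC(=O)COc1ccc(C(=O)OC)cc1OC
F10 | step 5 | mixed anhydride of F9 with pivalic acid | CC(C)(C)C(=O)OC(=O)COc1ccc(C(=O)OC)cc1OC
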